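**Retrosynthetic overview** (benzofuran numbering O1, C2, C3, C3a, C4 to C7, C7a; ring A = the 4-hydroxy-3,5-dimethoxyphenyl ring on C2, ring B = the benzo ring)
1. The allylic alcohol comes from an (E)-acrylate and the acrylate from a C5 formyl group; both silyl ethers are removed last.
2. The dihydrofuran ring is opened at O1–C7a to a C2 alkoxide and a C7a–F arene; closure is an intramolecular SNAr, run in one pot with the Horner–Wadsworth–Emmons extension at C5.
3. Enabling feature: C5 of ring B is para to C7a, so the future propenol chain, held at the aldehyde oxidation level, stabilises the Meisenheimer complex at C7a; the fluorine at C7a earlier directs lithiation to the neighbouring C3a.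
4. The C2–C3 bond and both stereocentres come from an Evans syn-aldol of a ring B arylacetyl imide with O-silylated syringaldehyde; the syn aldol (O1 and ring B syn) becomes the 2,3-trans ring.
5. Ring order: rings A and B are bought as arenes; the dihydrofuran ring is the only ring formed, in step 9.

Key step: step 9

Remark: compounds 1 and 8 and the oxazolidinone auxiliary are taken as commercial; the same atom numbering is used for the open-chain precursors.

**Step 1**
Reactants: 1 4-fluoro-3-methoxybenzaldehyde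
Product: 2 2-(4-fluoro-3-methoxyphenyl)-1,3-dioxolane
Conditions: ethylene glycol, TsOH (cat.), toluene, reflux, Dean–Stark
Reagents that add atoms: ethylene glycol OCCO
Why: Acid-catalysed acetalisation with azeotropic removal of water masks the formyl group as a base-stable dioxolane, so that the aryllithium, enolate and hydride chemistry ahead cannot touch the future C5 carbon.

**Step 2**
Reactants: 2 2-(4-fluoro-3-methoxyphenyl)-1,3-dioxolane
Product: 4 2-[5-(1,3-dioxolan-2-yl)-2-fluoro-3-methoxyphenyl]ethan-1-ol, via aryllithium 3 (not isolated)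
Conditions: 2,2,6,6-tetramethylpiperidine, n-BuLi, THF, −78 °C; then BF3·OEt2, ethylene oxide, −78 °C
Reagents that add atoms: ethylene oxide C1CO1
Why: Directed ortho-metalation, in which the hindered amide base should take the acidic and least hindered ring proton ortho to fluorine (future C3a), and the aryllithium, kept at −78 °C so that LiF is not lost to an aryne, opens BF3-activated ethylene oxide.

**Step 3**
Reactants: 4 2-[5-(1,3-dioxolan-2-yl)-2-fluoro-3-methoxyphenyl]ethan-1-ol
Product: 5 [5-(1,3-dioxolan-2-yl)-2-fluoro-3-methoxyphenyl]acetic acid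
Conditions: TEMPO (cat.), NaOCl (cat.), NaClO2, MeCN/aq. NaH2PO4–Na2HPO4 (pH 6.7), 35 °C
Reagents that add atoms: sodium chlorite [Na+].[O-]Cl=O
Why: A TEMPO/hypochlorite-catalysed alcohol oxidation coupled to a Pinnick-type chlorite oxidation of the aldehyde carries the primary alcohol to the arylacetic acid near neutral pH, where the dioxolane should survive.

**Step 4**
Reactants: 5 [5-(1,3-dioxolan-2-yl)-2-fluoro-3-methoxyphenyl]acetic acid
Product: 7 (4S)-4-benzyl-3-{[5-(1,3-dioxolan-2-yl)-2-fluoro-3-methoxyphenyl]acetyl}-1,3-oxazolidin-2-one, via pivalic mixed anhydride 6 (not isolated)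
Conditions: t-BuCOCl, Et3N, THF, −20 °C; then (S)-4-benzyl-1,3-oxazolidin-2-one, LiCl, −20 °C to rt
Reagents that add atoms: (S)-4-benzyl-1,3-oxazolidin-2-one O=C1N[C@@H](Cc2ccccc2)CO1
Why: N-Acylation of the oxazolidinone through the mixed pivalic anhydride (LiCl/Et3N variant) attaches the Evans auxiliary under conditions that leave the acetal alone.

**Step 5**
Reactants: 8 syringaldehyde (4-hydroxy-3,5-dimethoxybenzaldehyde)
Product: 9 3,5-dimethoxy-4-[(triisopropylsilyl)oxy]benzaldehyde
Conditions: i-Pr3SiCl, imidazole, DMF, rt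
Reagents that add atoms: chlorotriisopropylsilane CC(C)[Si](Cl)(C(C)C)C(C)C
Why: Silylation of the hindered phenol gives a fluoride-labile ether that should tolerate the boron enolate, LiBH4, alkoxide and i-Bu2AlH steps.

**Step 6**
Reactants: 7 (4S)-4-benzyl-3-{[5-(1,3-dioxolan-2-yl)-2-fluoro-3-methoxyphenyl]acetyl}-1,3-oxazolidin-2-one; 9 3,5-dimethoxy-4-[(triisopropylsilyl)oxy]benzaldehyde
Product: 11 (4S)-4-benzyl-3-[(2S,3S)-2-[5-(1,3-dioxolan-2-yl)-2-fluoro-3-methoxyphenyl]-3-hydroxy-3-{3,5-dimethoxy-4-[(triisopropylsilyl)oxy]phenyl}propanoyl]-1,3-oxazolidin-2-one, via (Z)-boron enolate 10 (not isolated)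
Conditions: Bu2BOTf, i-Pr2NEt, CH2Cl2, −78 to 0 °C; then 9, −78 to 0 °C; then MeOH, aq. KH2PO4/K2HPO4 (pH 7), H2O2, 0 °C
Reagents that add atoms: none
Why: Evans syn-aldol reaction, in which the (Z)-boron enolate adds through a chair Zimmerman–Traxler transition state on the enolate face away from the benzyl group, setting the α-carbon (future C3) and the carbinol carbon (future C2) together as the (2S,3S) syn pair that becomes 2,3-trans after ring closure.

**Step 7**
Reactants: 11 the syn-aldol adduct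
Product: 13 3-[(1S,2R)-1,3-dihydroxy-1-{3,5-dimethoxy-4-[(triisopropylsilyl)oxy]phenyl}propan-2-yl]-4-fluoro-5-methoxybenzaldehyde, via diol acetal 12 (not isolated)
Conditions: LiBH4, MeOH (1 equiv), THF, 0 °C; then 1 M HCl, THF, rt
Reagents that add atoms: water O
Why: Reductive removal of the auxiliary by hydride attack at the exocyclic imide carbonyl gives the 1,3-diol without touching either stereocentre, and dilute aqueous acid then hydrolyses the dioxolane to unveil the para-formyl activating group.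

**Step 8**
Reactants: 13 the diol aldehyde
Product: 14 4-fluoro-3-[(1S,2R)-1-hydroxy-1-{3,5-dimethoxy-4-[(triisopropylsilyl)oxy]phenyl}-3-[(triisopropylsilyl)oxy]propan-2-yl]-5-methoxybenzaldehyde
Conditions: i-Pr3SiCl, imidazole, DMF, 0 °C to rt
Reagents that add atoms: chlorotriisopropylsilane CC(C)[Si](Cl)(C(C)C)C(C)C
Why: Sterically controlled silylation should pick the primary hydroxyl over the hindered secondary benzylic one, so that only O1 can act as nucleophile in the ring closure, and the triisopropylsilyl group is chosen because it migrates between oxygens far more slowly than smaller silyl groups.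

**Step 9**
Reactants: 14 the fluoro aldehyde with free C2 hydroxyl
Product: 16 methyl (2E)-3-[(2S,3R)-2-{3,5-dimethoxy-4-[(triisopropylsilyl)oxy]phenyl}-7-methoxy-3-{[(triisopropylsilyl)oxy]methyl}-2,3-dihydro-1-benzofuran-5-yl]prop-2-enoate, via cyclised aldehyde 15 (not isolated)
Conditions: KOt-Bu (1.05 equiv), THF, −20 to 20 °C; then (MeO)2P(O)CH2CO2Me, KOt-Bu, THF, 0 to 20 °C
Reagents that add atoms: trimethyl phosphonoacetate COC(=O)CP(=O)(OC)OC
Why: The C2 alkoxide adds to C7a of ring B, the negative charge of the Meisenheimer complex is delocalised into the para formyl group at C5, and loss of fluoride restores the arene (addition–elimination SNAr; closest known type is the base-mediated cyclisation of 2-(2-fluoroaryl)ethanols carrying a para acceptor to 2,3-dihydrobenzofurans). The dihydrofuran ring closes as a five-membered ring onto the ipso carbon (formally 5-exo-trig). No stereocentre is made or broken: C2 and C3 keep the syn-aldol configuration, and at the alcohol oxidation level neither retro-aldol cleavage nor epimerisation at C3 is possible, so the ring should come out 2,3-trans. The step needs O1 to react and not the primary oxygen, which the slowly migrating triisopropylsilyl ether secures, and it needs C7a to be attacked in preference to the formyl group, which the reversibility of hemiacetal formation against the irreversible loss of fluoride secures. The phosphonate anion added next turns the spent activating group into the (E)-acrylate by Horner–Wadsworth–Emmons olefination, the E geometry following from the stabilised phosphonate.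

**Step 10**
Reactants: 16 the (E)-acrylate
Product: 17 (2E)-3-[(2S,3R)-2-{3,5-dimethoxy-4-[(triisopropylsilyl)oxy]phenyl}-7-methoxy-3-{[(triisopropylsilyl)oxy]methyl}-2,3-dihydro-1-benzofuran-5-yl]prop-2-en-1-ol
Conditions: i-Bu2AlH (3 equiv), CH2Cl2, −78 °C
Reagents that add atoms: none
Why: 1,2-Reduction of the α,β-unsaturated ester by i-Bu2AlH at low temperature should give the (E)-allylic alcohol without conjugate reduction or loss of the silyl ethers.

**Step 11**
Reactants: 17 the bis-silyl ether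
Product: 18 4-[(2S,3R)-3-(hydroxymethyl)-5-[(1E)-3-hydroxyprop-1-en-1-yl]-7-methoxy-2,3-dihydro-1-benzofuran-2-yl]-2,6-dimethoxyphenol (target)
Conditions: Bu4NF, AcOH, THF, 0 °C to rt
Reagents that add atoms: none
Why: Fluoride-mediated desilylation, buffered with acetic acid so that the phenoxide does not open the benzylic ether through a quinone methide, frees the phenol and the primary alcohol and leaves both stereocentres untouched.

**Compound list**
1 | 4-fluoro-3-methoxybenzaldehyde | COc1cc(C=O)ccc1F | starting material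
2 | 2-(4-fluoro-3-methoxyphenyl)-1,3-dioxolane | COc1cc(C2OCCO2)ccc1F | intermediate
3 | [5-(1,3-dioxolan-2-yl)-2-fluoro-3-methoxyphenyl]lithium | [Li]c1cc(C2OCCO2)cc(OC)c1F | intermediate
4 | 2-[5-(1,3-dioxolan-2-yl)-2-fluoro-3-methoxyphenyl]ethan-1-ol | COc1cc(C2OCCO2)cc(CCO)c1F | intermediate
5 | [5-(1,3-dioxolan-2-yl)-2-fluoro-3-methoxyphenyl]acetic acid | COc1cc(C2OCCO2)cc(CC(=O)O)c1F | intermediate
6 | [5-(1,3-dioxolan-2-yl)-2-fluoro-3-methoxyphenyl]acetic pivalic anhydride | COc1cc(C2OCCO2)cc(CC(=O)OC(=O)C(C)(C)C)c1F | intermediate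
7 | (4S)-4-benzyl-3-{[5-(1,3-dioxolan-2-yl)-2-fluoro-3-methoxyphenyl]acetyl}-1,3-oxazolidin-2-one | COc1cc(C2OCCO2)cc(CC(=O)N2[C@@H](Cc3ccccc3)COC2=O)c1F | intermediate
8 | syringaldehyde (4-hydroxy-3,5-dimethoxybenzaldehyde) | COc1cc(C=O)cc(OC)c1O | starting material
9 | 3,5-dimethoxy-4-[(triisopropylsilyl)oxy]benzaldehyde | COc1cc(C=O)cc(OC)c1O[Si](C(C)C)(C(C)C)C(C)C | intermediate
10 | (Z)-dibutylboron enolate of 7 | CCCCB(CCCC)O/C(=C\c1cc(C2OCCO2)cc(OC)c1F)N1[C@@H](Cc2ccccc2)COC1=O | intermediate
11 | (4S)-4-benzyl-3-[(2S,3S)-2-[5-(1,3-dioxolan-2-yl)-2-fluoro-3-methoxyphenyl]-3-hydroxy-3-{3,5-dimethoxy-4-[(triisopropylsilyl)oxy]phenyl}propanoyl]-1,3-oxazolidin-2-one | COc1cc(cc(OC)c1O[Si](C(C)C)(C(C)C)C(C)C)[C@@H](O)[C@@H](C(=O)N1[C@@H](Cc2ccccc2)COC1=O)c1cc(C2OCCO2)cc(OC)c1F | intermediate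
12 | (1S,2R)-2-[5-(1,3-dioxolan-2-yl)-2-fluoro-3-methoxyphenyl]-1-{3,5-dimethoxy-4-[(triisopropylsilyl)oxy]phenyl}propane-1,3-diol | COc1cc(cc(OC)c1O[Si](C(C)C)(C(C)C)C(C)C)[C@@H](O)[C@@H](CO)c1cc(C2OCCO2)cc(OC)c1F | intermediate
13 | 3-[(1S,2R)-1,3-dihydroxy-1-{3,5-dimethoxy-4-[(triisopropylsilyl)oxy]phenyl}propan-2-yl]-4-fluoro-5-methoxybenzaldehyde | COc1cc(cc(OC)c1O[Si](C(C)C)(C(C)C)C(C)C)[C@@H](O)[C@@H](CO)c1cc(C=O)cc(OC)c1F | intermediate
14 | 4-fluoro-3-[(1S,2R)-1-hydroxy-1-{3,5-dimethoxy-4-[(triisopropylsilyl)oxy]phenyl}-3-[(triisopropylsilyl)oxy]propan-2-yl]-5-methoxybenzaldehyde | COc1cc(cc(OC)c1O[Si](C(C)C)(C(C)C)C(C)C)[C@@H](O)[C@@H](CO[Si](C(C)C)(C(C)C)C(C)C)c1cc(C=O)cc(OC)c1F | intermediate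
15 | (2S,3R)-2-{3,5-dimethoxy-4-[(triisopropylsilyl)oxy]phenyl}-7-methoxy-3-{[(triisopropylsilyl)oxy]methyl}-2,3-dihydro-1-benzofuran-5-carbaldehyde | COc1cc([C@H]2Oc3c(OC)cc(C=O)cc3[C@@H]2CO[Si](C(C)C)(C(C)C)C(C)C)cc(OC)c1O[Si](C(C)C)(C(C)C)C(C)C | intermediate
16 | methyl (2E)-3-[(2S,3R)-2-{3,5-dimethoxy-4-[(triisopropylsilyl)oxy]phenyl}-7-methoxy-3-{[(triisopropylsilyl)oxy]methyl}-2,3-dihydro-1-benzofuran-5-yl]prop-2-enoate | COc1cc([C@H]2Oc3c(OC)cc(/C=C/C(=O)OC)cc3[C@@H]2CO[Si](C(C)C)(C(C)C)C(C)C)cc(OC)c1O[Si](C(C)C)(C(C)C)C(C)C | intermediate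
17 | (2E)-3-[(2S,3R)-2-{3,5-dimethoxy-4-[(triisopropylsilyl)oxy]phenyl}-7-methoxy-3-{[(triisopropylsilyl)oxy]methyl}-2,3-dihydro-1-benzofuran-5-yl]prop-2-en-1-ol | COc1cc([C@H]2Oc3c(OC)cc(/C=C/CO)cc3[C@@H]2CO[Si](C(C)C)(C(C)C)C(C)C)cc(OC)c1O[Si](C(C)C)(C(C)C)C(C)C | intermediate
18 | 4-[(2S,3R)-3-(hydroxymethyl)-5-[(1E)-3-hydroxyprop-1-en-1-yl]-7-methoxy-2,3-dihydro-1-benzofuran-2-yl]-2,6-dimethoxyphenol | COc1cc([C@H]2Oc3c(OC)cc(/C=C/CO)cc3[C@@H]2CO)cc(OC)c1O | target

**Step count and risks**
Total step count: 11. Longest linear sequence: 10 steps (steps 1 to 4 and 6 to 11).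

Steps most likely to fail:

1. Step 9. The alkoxide or tert-butoxide may engage the unprotected formyl group (hemiacetal formation followed by intermolecular hydride transfer) faster than the ring closes at the doubly ortho-substituted C7a. Fallback, from 14 and back at 15: the formyl group of 14 is first converted into the equally activating but alkoxide-inert nitrile (I2, aq. NH3, THF, rt), which should give 4-fluoro-3-[(1S,2R)-1-hydroxy-1-{3,5-dimethoxy-4-[(triisopropylsilyl)oxy]phenyl}-3-[(triisopropylsilyl)oxy]propan-2-yl]-5-methoxybenzonitrile F1. KOt-Bu in THF should then close the ring by the same SNAr to (2S,3R)-2-{3,5-dimethoxy-4-[(triisopropylsilyl)oxy]phenyl}-7-methoxy-3-{[(triisopropylsilyl)oxy]methyl}-2,3-dihydro-1-benzofuran-5-carbonitrile F2. Partial reduction with i-Bu2AlH (toluene, −78 °C, aqueous acid work-up) should return aldehyde 15, which is olefinated as in the second half of step 9.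

2. Step 2. Metalation may occur at the position between the methoxy and acetal groups instead of next to fluorine, or the aryllithium may lose LiF to an aryne before it is trapped. Fallback, from 2 and back at 5: iridium-catalysed C–H borylation of 2 ([Ir(OMe)(cod)]2, 4,4′-di-tert-butyl-2,2′-bipyridine, B2pin2, THF, 80 °C) is sterically directed to the only C–H bond whose sole ortho neighbour is fluorine, and should give 2-[5-(1,3-dioxolan-2-yl)-2-fluoro-3-methoxyphenyl]-4,4,5,5-tetramethyl-1,3,2-dioxaborolane F3. Suzuki–Miyaura-type coupling with ethyl bromoacetate (Pd(OAc)2, tri(1-naphthyl)phosphine, K3PO4, THF/H2O, rt) should give ethyl [5-(1,3-dioxolan-2-yl)-2-fluoro-3-methoxyphenyl]acetate F4. Saponification (LiOH, THF/H2O) then gives acid 5.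

3. Step 7. Under the basic borohydride conditions the hindered α-aryl aldol may fragment by retro-aldol cleavage, or hydride may attack the ring carbonyl of the auxiliary. Fallback, from 11 and back at 12: peroxide-assisted hydrolysis (LiOH, H2O2, THF/H2O, 0 °C) cleaves the exocyclic acyl bond and should give (2S,3S)-2-[5-(1,3-dioxolan-2-yl)-2-fluoro-3-methoxyphenyl]-3-hydroxy-3-{3,5-dimethoxy-4-[(triisopropylsilyl)oxy]phenyl}propanoic acid F5. Reduction of the free acid with BH3·SMe2 (THF, 0 °C), which is not basic, should give diol 12, and the acetal is then hydrolysed as in the second half of step 7.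

**Further compounds**
F1 | step 9 | 4-fluoro-3-[(1S,2R)-1-hydroxy-1-{3,5-dimethoxy-4-[(triisopropylsilyl)oxy]phenyl}-3-[(triisopropylsilyl)oxy]propan-2-yl]-5-methoxybenzonitrile | COc1cc(cc(OC)c1O[Si](C(C)C)(C(C)C)C(C)C)[C@@H](O)[C@@H](CO[Si](C(C)C)(C(C)C)C(C)C)c1cc(C#N)cc(OC)c1F
F2 | step 9 | (2S,3R)-2-{3,5-dimethoxy-4-[(triisopropylsilyl)oxy]phenyl}-7-methoxy-3-{[(triisopropylsilyl)oxy]methyl}-2,3-dihydro-1-benzofuran-5-carbonitrile | COc1cc([C@H]2Oc3c(OC)cc(C#N)cc3[C@@H]2CO[Si](C(C)C)(C(C)C)C(C)C)cc(OC)c1O[Si](C(C)C)(C(C)C)C(C)C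
F3 | step 2 | 2-[5-(1,3-dioxolan-2-yl)-2-fluoro-3-methoxyphenyl]-4,4,5,5-tetramethyl-1,3,2-dioxaborolane | COc1cc(C2OCCO2)cc(B2OC(C)(C)C(C)(C)O2)c1F
F4 | step 2 | ethyl [5-(1,3-dioxolan-2-yl)-2-fluoro-3-methoxyphenyl]acetate | CCOC(=O)Cc1cc(C2OCCO2)cc(OC)c1F
F5 | step 7 | (2S,3S)-2-[5-(1,3-dioxolan-2-yl)-2-fluoro-3-methoxyphenyl]-3-hydroxy-3-{3,5-dimethoxy-4-[(triisopropylsilyl)oxy]phenyl}propanoic acid | COc1cc(cc(OC)c1O[Si](C(C)C)(C(C)C)C(C)C)[C@@H](O)[C@@H](C(=O)O)c1cc(C2OCCO2)cc(OC)c1F
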